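The same 6.0 d is a long time for the target in one of these flasks and a short time in another, and that comparison is the thing I want to carry. The four flasks take one charge and differ in temperature.

all flasks: starting material 0.050 M; partner 2.00 equiv; protic impurity 0.0500 M; time 6.0 d

|  | temperature | remark |
|---|---|---|
| Monday's | 110 °C |  |
| Sunday's |  | at 60 °C until 4.0 d, from then on at 110 °C |
| Wednesday's | 60 °C |  |
| Saturday's | 85 °C |  |

- which flask leads in share of target in all that became target or homo product or isomer of the product ("all alike" within 1.5 percentage points) (Monday's / Sunday's / Wednesday's / Saturday's / all alike)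
- share of target in all that became target or homo product or isomer of the product, Monday's
- share of target in all that became target or homo product or isomer of the product, Sunday's
- share of target in all that became target or homo product or isomer of the product, Wednesday's
- share of target in all that became target or homo product or isomer of the product, Saturday's

- in percentages every species weighs as the starting material in it: one homo product counts as two
- two of one species on the left: rate k times its square, two consumed each time
- at 110 °C the constants are as listed, elsewhere as the activation energies and enthalpies make them

The target turns into the isomer of the product and back: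

target ⇌ isomer of the product (K6 = 0.93, k6 = 4.0 × 10⁻⁵ s⁻¹, Ea6 = 126 kJ mol⁻¹, ΔH6 = −24.0 kJ mol⁻¹)

The back constant of such a pair is the forward constant over the equilibrium constant, and any gap from equilibrium closes at the sum of the two. So the gap halves in the natural log of two divided by that sum. With 4.0 × 10⁻⁵ s⁻¹ and 0.93 this gives 2.32 h at 110 °C. I call this time the isomer half-life, both directions counted together, and I hold it against the time the flask has.

I solve the two ends first. Monday's flask runs for 62.1 isomer half-lives, a time far longer than one of them, so I expect the pair at equilibrium, which is thermodynamic control. Then c(isomer of the product) over c(target) is 0.93, and the target is 51.8% of the pair. Two open intermediate can also join to homo product, and that counts against the share, so I expect Monday's a little under this ceiling. Sunday's flask spends its last 2.00 d at 110 °C, which is 20.7 isomer half-lives, again far longer than one of them, so I put it near the same ceiling.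

At the cold end the isomer half-life of Wednesday's flask is 56.3 d, longer than its run. Target present from the first moment closes 7.12% of its gap, and target made later closes less. This is kinetic control: I do not expect the pair in Wednesday's flask to reach its equilibrium within its time. Wednesday's flask also loses share to homo product, in the race between open intermediate meeting second intermediate and open intermediate meeting itself, and my hand reckoning stops at that race. So I commit to Wednesday's leading, to Monday's and Sunday's near the ceiling, and to Saturday's at 85 °C lying between, without a number of my own for Wednesday's or Saturday's.

The forecast puts numbers on all four. It names Wednesday's as the leader and gives 50% for Monday's (48.5% to 51.5%), 49.5% for Sunday's (47.5% to 51%), 82% for Wednesday's (77% to 87%) and 64% for Saturday's (58% to 70%). Its ground at the cold end is that “the isomerisation barely moves in six days”.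

    starting material ⇌ open intermediate (K1 = 0.19, k1 = 3.7 × 10⁻⁵ s⁻¹, Ea1 = 120 kJ mol⁻¹, ΔH1 = −20.0 kJ mol⁻¹)
    partner → second intermediate (k2 = 2.1 × 10⁻⁵ s⁻¹, Ea2 = 118 kJ mol⁻¹)
    open intermediate + second intermediate → target (k3 = 2.9 × 10⁻⁴ M⁻¹ s⁻¹, Ea3 = 81.0 kJ mol⁻¹)
    2 open intermediate → homo product (k4 = 1.0 × 10⁻⁴ M⁻¹ s⁻¹, Ea4 = 99.0 kJ mol⁻¹)
    starting material + protic impurity → quenched substrate (k5 = 5.5 × 10⁻⁴ M⁻¹ s⁻¹, Ea5 = 83.0 kJ mol⁻¹)
    target ⇌ isomer of the product (K6 = 0.93, k6 = 4.0 × 10⁻⁵ s⁻¹, Ea6 = 126 kJ mol⁻¹, ΔH6 = −24.0 kJ mol⁻¹)
    (constants at 110 °C)

The flasks give 50.2% for Monday's, 51.8% for Sunday's, 82.0% for Wednesday's and 62.7% for Saturday's, so Wednesday's leads, as forecast. Wednesday's flask holds 0.0252% target at 6.00 d, with 73% of the starting material left. Wednesday's flask, left 60.0 d, gets 1.07 of its isomer half-lives and stands at 77.7%, with 0.918% isomer beside 4.70% target.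

All constants are made up; no experiment stands behind them.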